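The beta and eta runs end 0.6 percentage points apart in target, although eta holds twice beta's second reagent, while the epsilon run is still climbing at 5.00 h. Substrate and coupling partner give intermediate, second reagent turns intermediate into target and also slips reversibly into the dormant form, and substrate meeting target gives side product.

| flask | substrate | coupling partner | second reagent | remark | time |
|---|---|---|---|---|---|
| epsilon | 0.017 M | 0.0255 M | 0.023 M | run made earlier |  |
| beta | 0.017 M | 0.0255 M | 0.058 M | run made earlier |  |
| eta | 0.017 M | 0.0255 M | 0.12 M | run made earlier |  |
| amber | 0.017 M | 0.0255 M | 0.0200 M |  | 10 h |
| green | 0.017 M | 0.0255 M | 0.0400 M |  | 10 h |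
| ochre | 0.017 M | 0.0255 M | 0.0800 M |  | 10 h |
| blue | 0.017 M | 0.0255 M | 0.150 M |  | 10 h |

- epsilon (time / h: target / %, substrate / %): 0.667: 28.5, 36.4; 2.00: 52.5, 7.6; 3.00: 58.6, 3.2; 5.00: 65.7, 0
- beta (time / h: target / %, substrate / %): 0.667: 44.1, 35.7; 2.00: 66.9, 5.4; 3.00: 70.3, 1.0; 5.00: 72.4, 0.2
- eta (time / h: target / %, substrate / %): 0.667: 49.9, 34.4; 2.00: 67.3, 6.5; 3.00: 69.1, 1.8; 5.00: 71.8, 0.5

(each reading ± 0.5 percentage points)

- percent here means substrate units held: one side product counts as two
- the analysis behind the earlier runs scatters by 0.5 percentage points, standard deviation
- reactions considered so far: substrate + target -> side product; substrate + coupling partner -> intermediate; second reagent <-> dormant form; second reagent + intermediate -> target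
- "hardly changes" means that all values lie within two and a half points (for a concentration: within two and a half percent of the largest)

* amount of target at the end, in percent of the substrate charged for amber, green, ochre, blue, in this order
* the shape of the row from first to last (hardly changes / rises, then falls / rises all the way / falls all the way / falls, then rises)

I solve the flask at both ends. With plenty of second reagent, intermediate becomes target at once, target stands beside substrate, and the loss to side product, which I call the toll, runs high: beta's last reading leaves 27.6% of the charge outside target, and I take that as the toll of this end. With very little, target appears after substrate has gone, so the toll shrinks, but intermediate is left waiting. The real flask lies between, and its end target is the whole charge less toll less waiting intermediate.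

Substrate falls alike in epsilon and beta, 36.4% against 35.7% at 0.667 h, so I scale the toll with the target standing beside it. Over the first two readings epsilon's target is 0.730 of beta's, which puts epsilon's toll near 20.1%. Subtracting target and leftover substrate, 18.1% waits at 3.00 h and 14.2% at 5.00 h. The waiting half-life, the time in which intermediate halves late in the run (a pseudo-first-order half-life), is therefore 5.70 h, a rough reading of epsilon given the scatter of 0.5 points.

I treat amber as epsilon: by 10 h the waiting falls to 7.71%, leaving 72.2% target. Beta gains 2.1 points between 3.00 h and 5.00 h, less than epsilon's 7.1 points, so for green I count no waiting and interpolate the toll to 23.8%, which gives 76.2%. Ochre and blue I place at the last readings of beta and eta, 72.4% and 71.8%.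

The forecast reads 71.5%, 75%, 72.5% and 71.5%, shape rises, then falls, with its green under mine, on the ground that “less reagent means less side product, because target builds up after substrate has gone, but late conversion becomes slow”.

The flasks give 71.9%, 74.9%, 71.7% and 70.2%: rises, then falls.

    substrate + target → side product (k = 0.564 /M/min)
    substrate + coupling partner → intermediate (k = 1.24 /M/min)
    second reagent ⇌ dormant form (K = 3.03, k = 0.00946 /min)
    second reagent + intermediate → target (k = 2.07 /M/min)

Carried to amber, the waiting half-life of 5.70 h takes the 18.5% of intermediate standing at 5.00 h to 10.1% at 10.0 h, and amber holds 8.50%. In green, intermediate falls from 1.44% to 0.0369% over the same span, a waiting half-life of 0.947 h on average, shorter than 5.70 h, with unbound second reagent at 10.0 h standing at 0.00622 M against amber's 0.00124 M.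

Readings and results are simulated with made-up constants.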